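**Strategy**

Everything rests on disconnecting N1–C7a of the pyrrole ring. On the benzene ring, the bromines at C4 and C6 and the nitrogen at C7a are mutually meta around C3a, so the indole maps onto a 2,4,6-tribromophenyl group whose two ortho bromines are equivalent. A copper-catalysed intramolecular amide N-arylation of racemic 2-(methylsulfanyl)-2-(2,4,6-tribromophenyl)acetamide, the precursor, therefore closes the five-membered lactam ring, sets the 4,6-dibromo pattern and carries the C3 sulfide through in a single operation. The lactam carbonyl of the resulting oxindole is finally exchanged for the C2 bromine with POBr3, so the thioether is never exposed to an oxidising bromine source.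

Key step: step 5

Remark: the carbon that becomes C3 is a stereocentre in 4, 5, 7, 8 and 9; all are handled as racemates because this carbon is sp2 in the target. Ethyl glyoxylate is assumed to be used as the monomer, freshly distilled from its commercial toluene solution.

**Route**

Step 1
Reactants: 1 1,3,5-tribromobenzene; 2 ethyl glyoxylate
Product: 4 racemic ethyl 2-hydroxy-2-(2,4,6-tribromophenyl)acetate, via 2,4,6-tribromophenyllithium 3 (not isolated)
Conditions: LiN(iPr)2 (1.05 equiv), THF, −78 °C, 45 min; then 2 (1.5 equiv), −78 °C; 1 M HCl quench
Reagents that add atoms: none
Why: Deprotonation of 1 by LiN(iPr)2 at a ring hydrogen flanked by two bromines (all three are equivalent) should give aryllithium 3, which is stable to LiBr loss at −78 °C and adds to the aldehyde of 2 (organolithium 1,2-addition), the carbinol centre forming as a racemate that needs no control.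

Step 2
Reactants: 4 racemic ethyl 2-hydroxy-2-(2,4,6-tribromophenyl)acetate
Product: 5 racemic ethyl 2-(methanesulfonyloxy)-2-(2,4,6-tribromophenyl)acetate
Conditions: MsCl (1.3 equiv), Et3N (1.6 equiv), CH2Cl2, 0 °C
Reagents that add atoms: methanesulfonyl chloride, CS(=O)(=O)Cl
Why: O-sulfonylation of a secondary alcohol should proceed cleanly since the ester and the aryl bromides are inert to MsCl and Et3N, and the C–O bond, hence the racemic centre, is not touched.

Step 3
Reactants: 5 racemic ethyl 2-(methanesulfonyloxy)-2-(2,4,6-tribromophenyl)acetate; 6 sodium methanethiolate
Product: 7 racemic ethyl 2-(methylsulfanyl)-2-(2,4,6-tribromophenyl)acetate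
Conditions: NaSMe (1.2 equiv), DMF, 0 °C to rt, argon
Reagents that add atoms: none
Why: SN2 displacement of an α-sulfonyloxy ester by a small, soft, weakly basic thiolate is activated by the neighbouring carbonyl and cannot be diverted to elimination (no β-hydrogen) or to SNAr (unactivated aryl bromides); inversion of a racemate gives a racemate.

Step 4
Reactants: 7 racemic ethyl 2-(methylsulfanyl)-2-(2,4,6-tribromophenyl)acetate
Product: 8 racemic 2-(methylsulfanyl)-2-(2,4,6-tribromophenyl)acetamide
Conditions: NH3 (7 M in MeOH, large excess), sealed tube, 60 °C
Reagents that add atoms: ammonia, N
Why: Ammonolysis of an ester (nucleophilic acyl substitution, helped by transesterification to the methyl ester and by the inductive pull of the α-sulfur) should give the primary amide, while sulfide and aryl bromides do not react with ammonia and the α-centre stays racemic.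

Step 5
Reactants: 8 racemic 2-(methylsulfanyl)-2-(2,4,6-tribromophenyl)acetamide
Product: 9 racemic 4,6-dibromo-3-(methylsulfanyl)indolin-2-one
Conditions: CuI (10 mol%), N,N'-dimethylethylenediamine (20 mol%), K3PO4 (2 equiv), degassed 1,4-dioxane (0.05 M), 90 °C, argon
Reagents that add atoms: none
Why: Base and the CuI–diamine complex should convert the primary amide into a monovalent copper amidate, to which the ortho C–Br bond held beside it adds oxidatively (formally giving trivalent copper) before C–N reductive elimination forms N1–C7a and K3PO4 takes up the HBr. The closest known reaction is the copper/diamine-catalysed Goldberg amidation of aryl bromides, applied intramolecularly to 2-(2-haloaryl)acetamides to make oxindoles. The five-membered lactam ring (N1–C2–C3–C3a–C7a) closes by intramolecular N-arylation in a 5-exo sense, the breaking C–Br bond lying outside the new ring. No stereocentre is created; the existing C3 centre is racemic and may epimerise under the base without consequence. The step needs ortho over para selectivity and cyclisation over intermolecular coupling: the one-carbon tether lets the amidate reach only the two ortho carbons, which interchange by rotation about the C(sp3)–aryl bond and give the same oxindole, while the para bromine is out of reach and becomes C6–Br. Dilution, the higher reactivity of a primary amide compared with the lactam product, and exclusion of air (which could oxidise C3 of the oxindole anion) should guard against oligomers, N-arylated product and 3-hydroxylation.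

Step 6
Reactants: 9 racemic 4,6-dibromo-3-(methylsulfanyl)indolin-2-one
Product: 10 2,4,6-tribromo-3-(methylsulfanyl)-1H-indole
Conditions: POBr3 (2.5 equiv), imidazole (1.2 equiv), 1,2-dichloroethane, 80 °C; then ice-water
Reagents that add atoms: phosphoryl tribromide, O=P(Br)(Br)Br
Why: Deoxybromination of a lactam with POBr3 (Vilsmeier–Haack-type activation) should proceed by O-phosphorylation to an imidoyl dibromophosphate, bromide addition at C2 with loss of the phosphate, and loss of the C3 proton to aromatise the 2-bromo-3H-indole, which erases the C3 stereocentre; no electrophilic bromine is present, so the sulfide, C5 and C7 stay untouched, and imidazole buffers the acid.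

**Compound list**

1 | 1,3,5-tribromobenzene | Brc1cc(Br)cc(Br)c1 | starting material
2 | ethyl glyoxylate | CCOC(=O)C=O | starting material
3 | 2,4,6-tribromophenyllithium | [Li]c1c(Br)cc(Br)cc1Br | intermediate (not isolated)
4 | racemic ethyl 2-hydroxy-2-(2,4,6-tribromophenyl)acetate | CCOC(=O)C(O)c1c(Br)cc(Br)cc1Br | intermediate
5 | racemic ethyl 2-(methanesulfonyloxy)-2-(2,4,6-tribromophenyl)acetate | CCOC(=O)C(OS(C)(=O)=O)c1c(Br)cc(Br)cc1Br | intermediate
6 | sodium methanethiolate | [Na+].[S-]C | starting material
7 | racemic ethyl 2-(methylsulfanyl)-2-(2,4,6-tribromophenyl)acetate | CCOC(=O)C(SC)c1c(Br)cc(Br)cc1Br | intermediate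
8 | racemic 2-(methylsulfanyl)-2-(2,4,6-tribromophenyl)acetamide | CSC(C(N)=O)c1c(Br)cc(Br)cc1Br | intermediate
9 | racemic 4,6-dibromo-3-(methylsulfanyl)indolin-2-one | CSC1C(=O)Nc2cc(Br)cc(Br)c12 | intermediate
10 | 2,4,6-tribromo-3-(methylsulfanyl)-1H-indole | CSc1c(Br)[nH]c2cc(Br)cc(Br)c12 | target

**Step count**

Total steps: 6. Longest linear sequence: 6 steps (1 to 10).

**Steps most likely to fail**

Step 5 (key step). The cyclisation may be slowed by sulfide binding to copper. The para bromine may then enter intermolecular amidation and give oligomers, the lactam N–H of the product may be arylated further, or copper-mediated hydrodebromination may erode the bromine pattern. The fallback forms the C3–C3a bond instead of N1–C7a. It sets out from 1, used in excess, which is mono-aminated with aqueous NH3 (CuI, L-proline, K2CO3, DMSO, 80 °C) to 3,5-dibromoaniline F1 (also a commercial compound). A Gassman oxindole synthesis follows: tBuOCl in CH2Cl2 at −65 °C, then ethyl 2-(methylsulfanyl)acetate, then Et3N. The azasulfonium ylide should undergo the [2,3]-sigmatropic shift to either of the two equivalent ortho carbons and give racemic ethyl 2-(2-amino-4,6-dibromophenyl)-2-(methylsulfanyl)acetate F2. Stirring F2 with dilute aqueous HCl should close the lactam, and the route is rejoined at 9.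

Step 6. Activation of the electron-poor lactam may be incomplete. Under the hot acidic conditions the methylsulfanyl group may be lost or may migrate, and the 2-bromoindole may decompose. The fallback sets out from 9. Reduction with iBu2AlH (toluene/CH2Cl2, 0 °C to rt, acidic work-up) should give the hemiaminal, which dehydrates to 4,6-dibromo-3-(methylsulfanyl)-1H-indole F3. Bromination of F3 with NBS (1.0 equiv, CH2Cl2, −78 to 0 °C) should then occur at C2, the only free pyrrole position, the benzene ring being deactivated by its two bromines. This rejoins the route at 10, at the price of exposing the sulfide briefly to an electrophilic bromine source.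

Step 1. The aryllithium may be protonated by hydrate or oligomer left in the glyoxylate, it may lose LiBr to an aryne if the temperature drifts upward, and the addition to the aldehyde may be incomplete. The fallback sets out from 3, made from 1 as in step 1. Addition of 3 to an excess of diethyl oxalate (THF, −78 °C, inverse addition) should give ethyl 2-oxo-2-(2,4,6-tribromophenyl)acetate F4, because the tetrahedral adduct survives at low temperature and prevents a second addition. Reduction of the ketone of F4 with NaBH4 (EtOH, −20 °C) rejoins the route at 4.

**Further compounds**

F1 | step 5 | 3,5-dibromoaniline | Nc1cc(Br)cc(Br)c1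
F2 | step 5 | racemic ethyl 2-(2-amino-4,6-dibromophenyl)-2-(methylsulfanyl)acetate | CCOC(=O)C(SC)c1c(N)cc(Br)cc1Br
F3 | step 6 | 4,6-dibromo-3-(methylsulfanyl)-1H-indole | CSc1c[nH]c2cc(Br)cc(Br)c12
F4 | step 1 | ethyl 2-oxo-2-(2,4,6-tribromophenyl)acetate | CCOC(=O)C(=O)c1c(Br)cc(Br)cc1Br
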